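## The problem

CNP0297675.1 is a 3-prenylflavone. Ring A (C4a–C8a) is a fully substituted phloroglucinol with free hydroxyls on C5 and C7, a prenyl group on C6 and a (2R)-2-hydroxy-3-methylbut-3-enyl chain on C8. Ring C carries a second prenyl group on C3, and ring B is a 2,4-dihydroxyphenyl group on C2. The ring fusion is ordinary flavone connectivity, so the difficulty is positional: ring A holds two different carbon groups and three oxygens (O5, O7 and the C8a oxygen that becomes O1), and closing ring C onto O5 instead of the C8a oxygen would exchange the C6 and C8 groups. The only stereocentre, C2″ of the C8 chain, is remote from every other directing element; it can neither be controlled by the skeleton nor control anything, so a chiral catalyst or reagent must set it and the route must then carry it untouched. Three electron-rich alkenes, an allylic secondary alcohol and phenols ortho to them exclude hydrogenolysis, late strong protic or Lewis acids (chroman formation, ionization of the allylic alcohol) and electrophilic oxidants. The last protecting groups therefore have to fall to fluoride, zerovalent palladium or a chelation-specific reagent. The feature that opens the way is the order of substituents round ring A: hydroxyl on C8a, carbon on C8, oxygen on C7, carbon on C6, oxygen on C5, hydrogen on C4a. This is the pattern produced when the two carbons of a siloxyalkyne (C8, C7) are inserted between the carbonyl carbon (C8a) and the α-carbon (C6) of a vinylketene whose other two carbons bring the C5 oxygen and the unsubstituted C4a.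

## Retrosynthesis

Protecting groups. Target 36 is traced to bis(allyl) ether 35, this to the silyl ethers 34 (triisopropylsilyl on O7, tert-butyldiphenylsilyl on the carbinol) and this to 5-O-methyl ether 33. Each group leaves under conditions that spare prenyl groups and the allylic alcohol: palladium-catalysed allyl transfer, fluoride, and chelation-assisted demethylation next to the C4 carbonyl. The methyl group is not an extra burden: it is the oxygen substituent that the ring A construction delivers at C5. It is removed first, while every other oxygen is still masked and only one chelating site exists.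

Ring C. In 33 the O1–C2 and C2–C3 bonds are cut, which leads through diketone 31 to hydroxy ketone 26 and acid 29 (used as chloride 30). This Baker–Venkataraman cut is preferred to chalcone oxidation, which needs oxidants that attack prenyl groups, and to an alkyne annulation, which would still need a ring A aldehyde of the same complexity. Ketone 26 already holds the C3 prenyl group in its side chain, and its O5 is methylated, so only the C8a oxygen can close. The forward reactions must acylate a hindered enolate on carbon and dehydrate under acid mild enough for three alkenes.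

C4a–C4 bond. Ketone 26 is cut between the ring and the carbonyl group, giving methoxymethyl ether 20 (through ketone 25) and Weinreb amide 23; 20 is the ether of phenol 19. C4a is the only unsubstituted ring carbon and lies between two oxygens, so directed lithiation replaces a Fries or Friedel–Crafts acylation whose Lewis acids the prenyl groups would not survive. The forward step must lithiate the ring faster than the benzylic–allylic methylene groups, and the temporary acetal on O8a must leave under dilute acid, which its position ortho to the new ketone makes easy.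

Ring A (key disconnection). Phenol 19 is cut at C8a–C8, C7–C6 and C8a–C4a, giving cyclobutenone 7 and siloxyalkyne 14. Every ring carbon arrives with its substituent, and the three oxygens arrive differentiated as free hydroxyl (O8a), silyl ether (O7) and methyl ether (O5). Substitution of a preformed phloroglucinol would have to place two different carbon groups and distinguish three oxygens by reactivity alone. The precursors are a four-membered ring with nine heavy atoms besides the prenyl group and an acyclic alkyne with one stereocentre. The forward reaction needs regioselective ketene–alkyne cycloaddition and ring opening of 7 at a temperature that 14 survives.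

Siloxyalkyne. In 14 the O–C(sp) bond is cut back to terminal alkyne 11 (acetylide oxidation to the ynolate, O-silylation), and 11 is the silyl ether of alcohol 10. Alcohol 10 is cut at C3–C4 into methacrolein 8 and allenylboronate 9. This takes three steps, against four for an aldol and ester-homologation sequence. The forward propargylation must discriminate the faces of a small α-branched enal under catalyst control.

Cyclobutenone. In 7 both ring bonds to the ketene carbons are cut, giving ynol ether 4 and ketene 6 (from acetone 5); 4 is cut at the propargylic bond into chloroacetal 1 and prenyl bromide 2. The polarity of the ynol ether fixes prenyl at C2 and methoxy at C3, whereas C-alkylation of a cyclobutane-1,3-dione would leave C/O selectivity open. The forward cycloaddition must take the alkyne and leave the trisubstituted alkene alone.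

Small fragments. Acid 29 comes from 2,4-dihydroxybenzoic acid 27 by exhaustive allylation (ester 28) and saponification. Amide 23 comes from 5-methylhex-4-enoic acid 21 through acyl imidazole 22.

## Roads not taken

Alternative 1: The C8 chain is traced to an epoxide, and ring A is reduced to the mirror-symmetric arene A1, which carries a single prenyl group between two methoxymethyl ethers and an allyl ether as a tag on the para oxygen. The forward key step is a Shi epoxidation of the trisubstituted alkene of A1 (dioxirane from a fructose-derived ketone and KHSO5) to the (R)-epoxide A2, followed later by base-induced opening to the allylic alcohol. Its merits are real. Trisubstituted alkenes are the best substrate class for this catalyst, the feedstock is cheaper than anything in the chosen plan, and the symmetry of A1 makes the two oxygens flanking the chain equivalent, so either may become O1. Its weak points come after A2: ring A still lacks the C6 prenyl group and the C4a acyl group. These must be introduced by electrophilic substitution or Claisen chemistry on an electron-rich ring that already carries an acid-sensitive epoxide or allylic alcohol. The dioxirane may also attack the electron-rich arene. In the stereocentre-setting step this road is at least as good as the chosen one. The chosen plan sets against it that no substituent is introduced on a completed, sensitive ring and that all positions are fixed by construction.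

Alternative 2: Ring A is cut at C5–C6, leaving ring C as the fully substituted pyranone A3, with a methyl ester on the future C4a and a branched ketone chain on the future C8a. Under Mg(OMe)2 or an amidine base the C6 enolate attacks the ester (Dieckmann-type, 6-exo-trig), and enolization with loss of methanol gives the 5,7-dihydroxyflavone A4. This road is better than the chosen plan in protecting-group economy: O5 and O7 appear as free phenols in one step, ring C regiochemistry is settled beforehand, and no demethylation is needed. Its weakness is A3 itself. Assembling a pyranone with four different substituents, one of them a ketone chain carrying the silylated carbinol, is longer than the whole chosen approach to ring A. The pyranone is also open to conjugate attack by alkoxide, and the C8 hydrogen, acidified by both the ketone and the pyranone, favours the unproductive enolate. The chosen plan answers with key-step precursors made in two and three steps and a cascade of a known type, and pays with the O5 methyl ether and the temporary acetal on O8a.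

Alternative 3: Ring C is cut at C4–C3 and O1–C2 into salicylaldehyde A5 and aryl prenyl alkyne A6. These would be joined by aldehyde C–H activation with [Cp*RhCl2]2 (trivalent rhodium), alkyne insertion and C–O bond formation, with Cu(OAc)2 as oxidant, to give the protected flavone A7. In convergence this is the best ring C closure: one step joins both halves and brings in the C3 prenyl group, where the chosen plan needs four steps. Aryl–alkyl alkynes normally insert with the aryl group next to oxygen, as required. The weak points are several. A5 is a hexasubstituted ring whose synthesis is the unsolved ring A problem. A6 is a skipped enyne that can isomerize to an allene under acetate and metal. Both partners are crowded at the reacting centres. Divalent copper at elevated temperature meets an electron-rich phenol flanked by alkenes. The four methoxymethyl groups of A7 must finally leave under acid next to prenyl groups and the allylic alcohol. The chosen plan sets against the better convergence a solution for ring A and an end game free of acid.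

Key step: step 6

Remark: ketene 6 is generated from acetone 5 in a ketene lamp and used at once; 9 and 21 are treated as catalogue compounds.

## Route

Step 1
Reactants: 1 2-chloro-1,1-dimethoxyethane; 2 1-bromo-3-methylbut-2-ene (prenyl bromide)
Product: 4 1-methoxy-5-methylhex-4-en-1-yne, via sodium methoxyethynide 3 (not isolated)
Conditions: NaNH2 (3 equiv), liq. NH3, −33 °C; then 2, −33 °C; NH4Cl
Reagents that add atoms: none
Why: Double elimination (methanol, then HCl) and deprotonation give the sodium alkoxyacetylide, as in the classical preparation of methoxyacetylene, and this is C-alkylated by the primary allylic bromide (SN2), as in the known preparation of 1-alkoxyalk-1-ynes in liquid ammonia.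

Step 2
Reactants: 4 1-methoxy-5-methylhex-4-en-1-yne; 5 acetone
Product: 7 3-methoxy-2-(3-methylbut-2-en-1-yl)cyclobut-2-en-1-one, via ketene 6 (not isolated)
Conditions: 5, ketene lamp (ca. 700 °C); gas stream into 4, CH2Cl2, 0 °C → rt
Reagents that add atoms: none
Why: Ketene–ynol ether [2+2] cycloaddition, the established route to 3-alkoxycyclobutenones; the alkyne carbon remote from oxygen attacks the ketene carbonyl carbon, which places prenyl at C2 and methoxy at C3, and the isolated trisubstituted alkene does not react with ketene at this temperature.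

Step 3
Reactants: 8 methacrolein; 9 allenylboronic acid pinacol ester
Product: 10 (3R)-2-methylhex-1-en-5-yn-3-ol
Conditions: (R)-TRIP [(R)-3,3′-bis(2,4,6-triisopropylphenyl)-1,1′-binaphthyl-2,2′-diyl hydrogen phosphate] (5 mol %), 4 Å MS, toluene, −20 °C
Reagents that add atoms: none
Why: Chiral phosphoric acid-catalysed propargylation of an aldehyde by an allenylboronate through a closed six-membered SE2′ transition state; the (R)-acid, bound to a boronate oxygen and the formyl hydrogen, should direct the propargyl group to the Re face as it does for aryl and alkenyl aldehydes, which sets C3 as R.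

Step 4
Reactants: 10 (3R)-2-methylhex-1-en-5-yn-3-ol
Product: 11 (3R)-3-(tert-butyldiphenylsilyloxy)-2-methylhex-1-en-5-yne
Conditions: TBDPSCl, imidazole, DMF, rt
Reagents that add atoms: tert-butyl(chloro)diphenylsilane, CC(C)(C)[Si](Cl)(c1ccccc1)c1ccccc1
Why: Standard silylation of a secondary alcohol; the diphenyl-tert-butylsilyl group is chosen because it must later survive dilute acid in steps 10 and 13 and still leave with fluoride.

Step 5
Reactants: 11 (3R)-3-(tert-butyldiphenylsilyloxy)-2-methylhex-1-en-5-yne
Product: 14 (4R)-4-(tert-butyldiphenylsilyloxy)-5-methyl-1-(triisopropylsilyloxy)hex-5-en-1-yne, via lithium acetylide 12 (not isolated), via lithium ynolate 13 (not isolated)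
Conditions: t-BuOOH, LiN(SiMe3)2 (2.2 equiv), THF, −78 → 0 °C; TIPSOTf, −78 °C
Reagents that add atoms: tert-butyl hydroperoxide, CC(C)(C)OO; triisopropylsilyl trifluoromethanesulfonate, CC(C)[Si](OS(=O)(=O)C(F)(F)F)(C(C)C)C(C)C
Why: Oxidation of a lithium acetylide by lithium tert-butylperoxide gives the ynolate, which the bulky silyl triflate captures on oxygen; this is the standard preparation of triisopropylsiloxyalkynes from terminal alkynes, and the carbinol centre is not involved.

Step 6
Reactants: 7 3-methoxy-2-(3-methylbut-2-en-1-yl)cyclobut-2-en-1-one; 14 (4R)-4-(tert-butyldiphenylsilyloxy)-5-methyl-1-(triisopropylsilyloxy)hex-5-en-1-yne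
Product: 19 2-[(2R)-2-(tert-butyldiphenylsilyloxy)-3-methylbut-3-en-1-yl]-5-methoxy-4-(3-methylbut-2-en-1-yl)-3-(triisopropylsilyloxy)phenol, via vinylketene 15 (not isolated), via 4-vinylcyclobutenone 16 (not isolated), via dienylketene 17 (not isolated), via cyclohexa-2,4-dienone 18 (not isolated)
Conditions: 7 (1.0 equiv), 14 (1.2 equiv), toluene (0.3 M), sealed tube, 110 °C
Reagents that add atoms: none
Why: Thermal four-electron conrotatory opening of 7 gives vinylketene 15, whose ketene C=C bond adds to the siloxyalkyne in a [2+2] cycloaddition that forms C8a–C8 and C7–C6 and closes the four-membered ring of 16. A second four-electron opening of 16 gives dienylketene 17, which closes ring A by a six-electron disrotatory electrocyclization forming C8a–C4a (18), and tautomerization aromatizes 18 to phenol 19. The closest known reaction is the Danheiser benzannulation of cyclobutenones with siloxyalkynes, which gives resorcinol monosilyl ethers. No stereocentre is created: the quaternary carbon of 16 is transient, and the silylated carbinol carbon, three bonds from the reacting alkyne, is a spectator under neutral thermal conditions. The step needs regioselectivity in the [2+2] event, and the polarization of the ynol ether secures it: the alkyne carbon remote from oxygen is nucleophilic and bonds to the electrophilic ketene carbonyl carbon, so the chain lands on C8 beside the new hydroxyl and the siloxy group on C7 beside the prenyl-bearing C6. It also needs chemoselectivity for the alkyne over three alkenes, which ketenes show toward electron-rich alkynes. The methoxy-bearing carbon of 7 becomes C5 and its methylene carbon becomes the unsubstituted C4a.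

Step 7
Reactants: 19 2-[(2R)-2-(tert-butyldiphenylsilyloxy)-3-methylbut-3-en-1-yl]-5-methoxy-4-(3-methylbut-2-en-1-yl)-3-(triisopropylsilyloxy)phenol
Product: 20 methoxymethyl ether of 19 [1-(methoxymethoxy) in place of the phenol hydroxyl]
Conditions: NaH, MOMCl, THF/DMF, 0 °C → rt
Reagents that add atoms: chloromethyl methyl ether, COCCl
Why: Williamson alkylation of the only free phenol; the acetal serves solely as directing group for the lithiation in step 9.

Step 8
Reactants: 21 5-methylhex-4-enoic acid
Product: 23 N-methoxy-N,5-dimethylhex-4-enamide, via 1-(5-methylhex-4-enoyl)imidazole 22 (not isolated)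
Conditions: 1,1′-carbonyldiimidazole (CDI), CH2Cl2, rt; MeNHOMe·HCl, rt
Reagents that add atoms: N,O-dimethylhydroxylamine hydrochloride, CNOC.Cl
Why: Acyl imidazole activation and aminolysis, the usual Weinreb amide synthesis.

Step 9
Reactants: 20 methoxymethyl ether of 19; 23 N-methoxy-N,5-dimethylhex-4-enamide
Product: 25 1-{3-[(2R)-2-(tert-butyldiphenylsilyloxy)-3-methylbut-3-en-1-yl]-6-methoxy-2-(methoxymethoxy)-5-(3-methylbut-2-en-1-yl)-4-(triisopropylsilyloxy)phenyl}-5-methylhex-4-en-1-one, via aryllithium 24 (not isolated)
Conditions: n-BuLi (1.3 equiv), THF, 0 °C; 23, −78 → 0 °C; aq. NH4Cl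
Reagents that add atoms: none
Why: Directed ortho-metalation at the only ring hydrogen, which lies between the methoxymethoxy and methoxy groups and is activated by both, followed by acylation with a Weinreb amide, which stops at the ketone stage; this forms the C4a–C4 bond without any Lewis acid.

Step 10
Reactants: 25 the aryl ketone of step 9
Product: 26 1-{3-[(2R)-2-(tert-butyldiphenylsilyloxy)-3-methylbut-3-en-1-yl]-2-hydroxy-6-methoxy-5-(3-methylbut-2-en-1-yl)-4-(triisopropylsilyloxy)phenyl}-5-methylhex-4-en-1-one
Conditions: 2 M aq. HCl, MeOH/THF, 40 °C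
Reagents that add atoms: none
Why: Acid-catalysed acetal exchange of an aryl methoxymethyl ether; the ether ortho to the ketone is the most labile kind and the freed phenol is hydrogen-bonded to the carbonyl group, while the tert-butyldiphenylsilyl and aryl triisopropylsilyl ethers tolerate dilute acid.

Step 11
Reactants: 27 2,4-dihydroxybenzoic acid
Product: 29 2,4-bis(allyloxy)benzoic acid, via allyl 2,4-bis(allyloxy)benzoate 28 (not isolated)
Conditions: allyl bromide (3.5 equiv), K2CO3, DMF, 60 °C; then 2 M aq. NaOH, MeOH, 60 °C; HCl to pH 2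
Reagents that add atoms: allyl bromide, C=CCBr; sodium hydroxide, [Na+].[OH-]
Why: Exhaustive Williamson and carboxylate alkylation followed by saponification of the allyl ester; aryl allyl ethers are inert to hydroxide.

Step 12
Reactants: 26 the hydroxy ketone of step 10; 29 2,4-bis(allyloxy)benzoic acid
Product: 31 1-[2,4-bis(allyloxy)phenyl]-3-aryl-2-(3-methylbut-2-en-1-yl)propane-1,3-dione (aryl = the ring A unit of 26; C2 epimers and enol forms), via 2,4-bis(allyloxy)benzoyl chloride 30 (not isolated)
Conditions: 29, (COCl)2, DMF (cat.), CH2Cl2, rt, evaporate; 26, LiN(SiMe3)2 (4 equiv), THF, −78 °C; 30, −78 °C → rt; aq. NH4Cl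
Reagents that add atoms: none
Why: One-flask Baker–Venkataraman-type synthesis of a 2-hydroxyaryl 1,3-diketone: excess amide base forms the phenoxide–enolate dianion of 26, its enolate carbon is acylated by the acid chloride, and the diketone is deprotonated at once, which prevents a second acylation.

Step 13
Reactants: 31 the 1,3-diketone of step 12
Product: 33 2-[2,4-bis(allyloxy)phenyl]-8-[(2R)-2-(tert-butyldiphenylsilyloxy)-3-methylbut-3-en-1-yl]-5-methoxy-3,6-bis(3-methylbut-2-en-1-yl)-7-(triisopropylsilyloxy)-4H-chromen-4-one, via 2-hydroxyflavanone hemiketal 32 (not isolated)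
Conditions: TsOH·H2O (10 mol %), toluene, 60 °C
Reagents that add atoms: none
Why: Acid-catalysed cyclodehydration, the closing step of the Baker–Venkataraman flavone synthesis: the C8a hydroxyl adds to the ring B carbonyl (6-exo-trig) and the hemiketal loses water through a cation stabilized by the 2,4-dialkoxyphenyl group; O5 is methylated and the ring B oxygens are allylated, so only the C8a oxygen can close and the C6 and C8 groups keep their places.

Step 14
Reactants: 33 the protected flavone of step 13
Product: 34 5-hydroxy analogue of 33 (5-OH in place of 5-OMe)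
Conditions: MgI2·OEt2 (3 equiv), toluene/Et2O, 60 °C; aq. NH4Cl/Na2S2O3
Reagents that add atoms: none
Why: Chelation-controlled demethylation: magnesium binds between the C4 carbonyl and the peri methoxy oxygen and iodide removes the methyl group by SN2; ethers without a neighbouring carbonyl group, silyl ethers and alkenes are not touched under these aprotic conditions.

Step 15
Reactants: 34 the 5-hydroxyflavone of step 14
Product: 35 2-[2,4-bis(allyloxy)phenyl]-5,7-dihydroxy-8-[(2R)-2-hydroxy-3-methylbut-3-en-1-yl]-3,6-bis(3-methylbut-2-en-1-yl)-4H-chromen-4-one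
Conditions: Bu4NF (4 equiv), THF, 0 °C → rt; aq. NH4Cl
Reagents that add atoms: none
Why: Fluoride-mediated desilylation of the aryl triisopropylsilyl ether and the secondary tert-butyldiphenylsilyl ether; the medium is basic, so the prenyl groups beside the freed phenols and the allylic alcohol are not at risk and the carbinol centre is untouched.

Step 16
Reactants: 35 the bis(allyl) ether of step 15
Product: 36 2-(2,4-dihydroxyphenyl)-5,7-dihydroxy-8-[(2R)-2-hydroxy-3-methylbut-3-en-1-yl]-3,6-bis(3-methylbut-2-en-1-yl)-4H-chromen-4-one (CNP0297675.1)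
Conditions: Pd(PPh3)4 (5 mol %), morpholine (10 equiv), THF, rt
Reagents that add atoms: none
Why: Tsuji–Trost deallylation: zerovalent palladium ionizes the aryl allyl ethers to π-allyl complexes that morpholine intercepts; prenyl groups and the free allylic alcohol have no leaving group and remain inert under these neutral conditions.

## Compound list

1 | 2-chloro-1,1-dimethoxyethane | COC(CCl)OC | starting material
2 | 1-bromo-3-methylbut-2-ene (prenyl bromide) | CC(C)=CCBr | starting material
3 | sodium methoxyethynide | [Na+].[C-]#COC | intermediate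
4 | 1-methoxy-5-methylhex-4-en-1-yne | COC#CCC=C(C)C | intermediate
5 | acetone | CC(C)=O | starting material
6 | ketene | C=C=O | intermediate
7 | 3-methoxy-2-(3-methylbut-2-en-1-yl)cyclobut-2-en-1-one | O=C1CC(OC)=C1CC=C(C)C | intermediate
8 | methacrolein (2-methylprop-2-enal) | C=C(C)C=O | starting material
9 | allenylboronic acid pinacol ester | C=C=CB1OC(C)(C)C(C)(C)O1 | starting material
10 | (3R)-2-methylhex-1-en-5-yn-3-ol | C=C(C)[C@H](O)CC#C | intermediate
11 | (3R)-3-(tert-butyldiphenylsilyloxy)-2-methylhex-1-en-5-yne | C=C(C)[C@H](O[Si](c1ccccc1)(c1ccccc1)C(C)(C)C)CC#C | intermediate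
12 | lithium acetylide of 11 | C=C(C)[C@H](O[Si](c1ccccc1)(c1ccccc1)C(C)(C)C)CC#C[Li] | intermediate
13 | lithium (4R)-4-(tert-butyldiphenylsilyloxy)-5-methylhex-5-en-1-yn-1-olate (ynolate) | C=C(C)[C@H](O[Si](c1ccccc1)(c1ccccc1)C(C)(C)C)CC#CO[Li] | intermediate
14 | (4R)-4-(tert-butyldiphenylsilyloxy)-5-methyl-1-(triisopropylsilyloxy)hex-5-en-1-yne | C=C(C)[C@H](O[Si](c1ccccc1)(c1ccccc1)C(C)(C)C)CC#CO[Si](C(C)C)(C(C)C)C(C)C | intermediate
15 | 2-(1-methoxyvinyl)-5-methylhexa-1,4-dien-1-one (vinylketene) | C=C(OC)C(CC=C(C)C)=C=O | intermediate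
16 | 2-[(2R)-2-(tert-butyldiphenylsilyloxy)-3-methylbut-3-en-1-yl]-4-(1-methoxyvinyl)-4-(3-methylbut-2-en-1-yl)-3-(triisopropylsilyloxy)cyclobut-2-en-1-one (C4 epimers) | C=C(C)[C@H](O[Si](c1ccccc1)(c1ccccc1)C(C)(C)C)CC1=C(O[Si](C(C)C)(C(C)C)C(C)C)C(CC=C(C)C)(C(OC)=C)C1=O | intermediate
17 | dienylketene from 16, ketene and methoxyvinyl groups cis on the central alkene | C=C(C)[C@H](O[Si](c1ccccc1)(c1ccccc1)C(C)(C)C)CC(=C=O)/C(O[Si](C(C)C)(C(C)C)C(C)C)=C(/CC=C(C)C)C(OC)=C | intermediate
18 | 2-[(2R)-2-(tert-butyldiphenylsilyloxy)-3-methylbut-3-en-1-yl]-5-methoxy-4-(3-methylbut-2-en-1-yl)-3-(triisopropylsilyloxy)cyclohexa-2,4-dien-1-one | C=C(C)[C@H](O[Si](c1ccccc1)(c1ccccc1)C(C)(C)C)CC1=C(O[Si](C(C)C)(C(C)C)C(C)C)C(CC=C(C)C)=C(OC)CC1=O | intermediate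
19 | 2-[(2R)-2-(tert-butyldiphenylsilyloxy)-3-methylbut-3-en-1-yl]-5-methoxy-4-(3-methylbut-2-en-1-yl)-3-(triisopropylsilyloxy)phenol | C=C(C)[C@H](O[Si](c1ccccc1)(c1ccccc1)C(C)(C)C)Cc1c(O[Si](C(C)C)(C(C)C)C(C)C)c(CC=C(C)C)c(OC)cc1O | intermediate
20 | methoxymethyl ether of 19 | C=C(C)[C@H](O[Si](c1ccccc1)(c1ccccc1)C(C)(C)C)Cc1c(O[Si](C(C)C)(C(C)C)C(C)C)c(CC=C(C)C)c(OC)cc1OCOC | intermediate
21 | 5-methylhex-4-enoic acid | CC(C)=CCCC(=O)O | starting material
22 | 1-(5-methylhex-4-enoyl)imidazole | CC(C)=CCCC(=O)n1ccnc1 | intermediate
23 | N-methoxy-N,5-dimethylhex-4-enamide | CC(C)=CCCC(=O)N(C)OC | intermediate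
24 | aryllithium from 20 (lithium on the carbon between OMe and OCH2OMe) | C=C(C)[C@H](O[Si](c1ccccc1)(c1ccccc1)C(C)(C)C)Cc1c(O[Si](C(C)C)(C(C)C)C(C)C)c(CC=C(C)C)c(OC)c([Li])c1OCOC | intermediate
25 | 1-{3-[(2R)-2-(tert-butyldiphenylsilyloxy)-3-methylbut-3-en-1-yl]-6-methoxy-2-(methoxymethoxy)-5-(3-methylbut-2-en-1-yl)-4-(triisopropylsilyloxy)phenyl}-5-methylhex-4-en-1-one | C=C(C)[C@H](O[Si](c1ccccc1)(c1ccccc1)C(C)(C)C)Cc1c(O[Si](C(C)C)(C(C)C)C(C)C)c(CC=C(C)C)c(OC)c(C(=O)CCC=C(C)C)c1OCOC | intermediate
26 | 1-{3-[(2R)-2-(tert-butyldiphenylsilyloxy)-3-methylbut-3-en-1-yl]-2-hydroxy-6-methoxy-5-(3-methylbut-2-en-1-yl)-4-(triisopropylsilyloxy)phenyl}-5-methylhex-4-en-1-one | C=C(C)[C@H](O[Si](c1ccccc1)(c1ccccc1)C(C)(C)C)Cc1c(O[Si](C(C)C)(C(C)C)C(C)C)c(CC=C(C)C)c(OC)c(C(=O)CCC=C(C)C)c1O | intermediate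
27 | 2,4-dihydroxybenzoic acid | O=C(O)c1ccc(O)cc1O | starting material
28 | allyl 2,4-bis(allyloxy)benzoate | C=CCOC(=O)c1ccc(OCC=C)cc1OCC=C | intermediate
29 | 2,4-bis(allyloxy)benzoic acid | O=C(O)c1ccc(OCC=C)cc1OCC=C | intermediate
30 | 2,4-bis(allyloxy)benzoyl chloride | O=C(Cl)c1ccc(OCC=C)cc1OCC=C | intermediate
31 | 1-[2,4-bis(allyloxy)phenyl]-3-{3-[(2R)-2-(tert-butyldiphenylsilyloxy)-3-methylbut-3-en-1-yl]-2-hydroxy-6-methoxy-5-(3-methylbut-2-en-1-yl)-4-(triisopropylsilyloxy)phenyl}-2-(3-methylbut-2-en-1-yl)propane-1,3-dione (C2 epimers, enol forms) | C=C(C)[C@H](O[Si](c1ccccc1)(c1ccccc1)C(C)(C)C)Cc1c(O[Si](C(C)C)(C(C)C)C(C)C)c(CC=C(C)C)c(OC)c(C(=O)C(CC=C(C)C)C(=O)c2ccc(OCC=C)cc2OCC=C)c1O | intermediate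
32 | 2-[2,4-bis(allyloxy)phenyl]-8-[(2R)-2-(tert-butyldiphenylsilyloxy)-3-methylbut-3-en-1-yl]-2-hydroxy-5-methoxy-3,6-bis(3-methylbut-2-en-1-yl)-7-(triisopropylsilyloxy)chroman-4-one (hemiketal, C2/C3 diastereomers) | C=C(C)[C@H](O[Si](c1ccccc1)(c1ccccc1)C(C)(C)C)Cc1c(O[Si](C(C)C)(C(C)C)C(C)C)c(CC=C(C)C)c(OC)c2C(=O)C(CC=C(C)C)C(O)(c3ccc(OCC=C)cc3OCC=C)Oc12 | intermediate
33 | 2-[2,4-bis(allyloxy)phenyl]-8-[(2R)-2-(tert-butyldiphenylsilyloxy)-3-methylbut-3-en-1-yl]-5-methoxy-3,6-bis(3-methylbut-2-en-1-yl)-7-(triisopropylsilyloxy)-4H-chromen-4-one | C=C(C)[C@H](O[Si](c1ccccc1)(c1ccccc1)C(C)(C)C)Cc1c(O[Si](C(C)C)(C(C)C)C(C)C)c(CC=C(C)C)c(OC)c2c(=O)c(CC=C(C)C)c(-c3ccc(OCC=C)cc3OCC=C)oc12 | intermediate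
34 | 2-[2,4-bis(allyloxy)phenyl]-8-[(2R)-2-(tert-butyldiphenylsilyloxy)-3-methylbut-3-en-1-yl]-5-hydroxy-3,6-bis(3-methylbut-2-en-1-yl)-7-(triisopropylsilyloxy)-4H-chromen-4-one | C=C(C)[C@H](O[Si](c1ccccc1)(c1ccccc1)C(C)(C)C)Cc1c(O[Si](C(C)C)(C(C)C)C(C)C)c(CC=C(C)C)c(O)c2c(=O)c(CC=C(C)C)c(-c3ccc(OCC=C)cc3OCC=C)oc12 | intermediate
35 | 2-[2,4-bis(allyloxy)phenyl]-5,7-dihydroxy-8-[(2R)-2-hydroxy-3-methylbut-3-en-1-yl]-3,6-bis(3-methylbut-2-en-1-yl)-4H-chromen-4-one | C=C(C)[C@H](O)Cc1c(O)c(CC=C(C)C)c(O)c2c(=O)c(CC=C(C)C)c(-c3ccc(OCC=C)cc3OCC=C)oc12 | intermediate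
36 | 2-(2,4-dihydroxyphenyl)-5,7-dihydroxy-8-[(2R)-2-hydroxy-3-methylbut-3-en-1-yl]-3,6-bis(3-methylbut-2-en-1-yl)-4H-chromen-4-one (CNP0297675.1) | C=C(C)[C@H](O)Cc1c(O)c(CC=C(C)C)c(O)c2c(=O)c(CC=C(C)C)c(-c3ccc(O)cc3O)oc12 | target

## Step count and least certain steps

Total: 16 steps. Longest linear sequence: 12 steps (steps 3, 4, 5, 6, 7, 9, 10, 12, 13, 14, 15, 16).

Step 6 (key step). The first ring opening may be slow, because the methoxy group stabilizes the cyclobutenone as a vinylogous ester. At the higher temperature then required, the siloxyalkyne may decompose and the product phenol may be acylated by remaining vinylketene. Fallback, from 14 (and 2) back to 19: the same vinylketene is generated below room temperature by 1,4-dehydrochlorination, so that cyclobutenone 7 is not needed. Methyl acetoacetate is C-prenylated with 2 (K2CO3, acetone) to methyl 2-acetyl-5-methylhex-4-enoate F1. O-methylation with trimethyl orthoformate and catalytic acid gives methyl 3-methoxy-2-(3-methylbut-2-en-1-yl)but-2-enoate F2 (either alkene geometry serves). LiOH gives 3-methoxy-2-(3-methylbut-2-en-1-yl)but-2-enoic acid F3, and oxalyl chloride gives 3-methoxy-2-(3-methylbut-2-en-1-yl)but-2-enoyl chloride F4. Slow addition of NEt3 to F4 and 14 in toluene at 0 °C → rt forms 15, which adds to 14 to give 16. Warming to 80 °C then completes the cascade through 17 and 18 to 19.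

Step 3. Facial discrimination may be poor for a small α-branched enal, and the volatile alcohol may be lost on isolation. Fallback, from 8 back to 14: an auxiliary-controlled acetate aldol followed by Kowalski ester homologation. The dianion of (R)-2-hydroxy-1,2,2-triphenylethyl acetate (LiN(iPr)2, then MgBr2, THF, −100 °C) adds to 8 to give (1R)-2-hydroxy-1,2,2-triphenylethyl (3R)-3-hydroxy-4-methylpent-4-enoate F5. The sense follows the known course of this reagent with α-branched aldehydes, and crystallization can raise the purity. K2CO3 in MeOH gives methyl (3R)-3-hydroxy-4-methylpent-4-enoate F6, and TBDPSCl with imidazole gives methyl (3R)-3-(tert-butyldiphenylsilyloxy)-4-methylpent-4-enoate F7. Treatment of F7 with CH2Br2 and lithium 2,2,6,6-tetramethylpiperidide at −78 °C, then LiN(SiMe3)2 and n-BuLi, rearranges the ester to ynolate 13, and TIPSCl traps it as 14.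

Step 9. The benzylic–allylic methylene of the C6 prenyl group may be deprotonated in competition with the ring, or the hindered aryllithium may enolize the amide instead of adding to it. Fallback, from 19 back to 26, which also avoids steps 7 and 10: magnesium-mediated ortho-formylation of the free phenol (MgCl2, NEt3, paraformaldehyde, MeCN, reflux) gives 3-[(2R)-2-(tert-butyldiphenylsilyloxy)-3-methylbut-3-en-1-yl]-2-hydroxy-6-methoxy-5-(3-methylbut-2-en-1-yl)-4-(triisopropylsilyloxy)benzaldehyde F8. Addition of 4-methylpent-3-enylmagnesium bromide (2.2 equiv, THF, −78 °C) gives the benzylic alcohol 2-(1-hydroxy-5-methylhex-4-en-1-yl) phenol F9, which is oxidized without delay (MnO2, CH2Cl2) to 26.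

Step 13. Acid may add the diketone enol oxygen to the C3 prenyl alkene, and dehydration may be slow at the crowded C3. Fallback, from 26 and 30 back to 33 without acid: heating 26 with 30 and 1,8-diazabicyclo[5.4.0]undec-7-ene in pyridine at 90 °C forms the aryl ester 2-acyl-6-substituted phenyl 2,4-bis(allyloxy)benzoate F10. Under these conditions F10 undergoes the Baker–Venkataraman acyl shift, and the resulting diketonate closes and loses hydroxide by an E1cB path to give 33.

## Further compounds

F1 | step 6 | methyl 2-acetyl-5-methylhex-4-enoate (racemic) | COC(=O)C(CC=C(C)C)C(C)=O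
F2 | step 6 | methyl 3-methoxy-2-(3-methylbut-2-en-1-yl)but-2-enoate (alkene geometry not defined) | COC(=O)C(CC=C(C)C)=C(C)OC
F3 | step 6 | 3-methoxy-2-(3-methylbut-2-en-1-yl)but-2-enoic acid | OC(=O)C(CC=C(C)C)=C(C)OC
F4 | step 6 | 3-methoxy-2-(3-methylbut-2-en-1-yl)but-2-enoyl chloride | ClC(=O)C(CC=C(C)C)=C(C)OC
F5 | step 3 | (1R)-2-hydroxy-1,2,2-triphenylethyl (3R)-3-hydroxy-4-methylpent-4-enoate | C=C(C)[C@H](O)CC(=O)O[C@H](c1ccccc1)C(O)(c1ccccc1)c1ccccc1
F6 | step 3 | methyl (3R)-3-hydroxy-4-methylpent-4-enoate | C=C(C)[C@H](O)CC(=O)OC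
F7 | step 3 | methyl (3R)-3-(tert-butyldiphenylsilyloxy)-4-methylpent-4-enoate | C=C(C)[C@H](O[Si](c1ccccc1)(c1ccccc1)C(C)(C)C)CC(=O)OC
F8 | step 9 | 3-[(2R)-2-(tert-butyldiphenylsilyloxy)-3-methylbut-3-en-1-yl]-2-hydroxy-6-methoxy-5-(3-methylbut-2-en-1-yl)-4-(triisopropylsilyloxy)benzaldehyde | C=C(C)[C@H](O[Si](c1ccccc1)(c1ccccc1)C(C)(C)C)Cc1c(O[Si](C(C)C)(C(C)C)C(C)C)c(CC=C(C)C)c(OC)c(C=O)c1O
F9 | step 9 | 6-[(2R)-2-(tert-butyldiphenylsilyloxy)-3-methylbut-3-en-1-yl]-2-(1-hydroxy-5-methylhex-4-en-1-yl)-3-methoxy-4-(3-methylbut-2-en-1-yl)-5-(triisopropylsilyloxy)phenol (carbinol epimers) | C=C(C)[C@H](O[Si](c1ccccc1)(c1ccccc1)C(C)(C)C)Cc1c(O[Si](C(C)C)(C(C)C)C(C)C)c(CC=C(C)C)c(OC)c(C(O)CCC=C(C)C)c1O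
F10 | step 13 | 6-[(2R)-2-(tert-butyldiphenylsilyloxy)-3-methylbut-3-en-1-yl]-3-methoxy-4-(3-methylbut-2-en-1-yl)-2-(5-methylhex-4-enoyl)-5-(triisopropylsilyloxy)phenyl 2,4-bis(allyloxy)benzoate | C=C(C)[C@H](O[Si](c1ccccc1)(c1ccccc1)C(C)(C)C)Cc1c(O[Si](C(C)C)(C(C)C)C(C)C)c(CC=C(C)C)c(OC)c(C(=O)CCC=C(C)C)c1OC(=O)c1ccc(OCC=C)cc1OCC=C
A1 | alternative 1 | 5-(allyloxy)-1,3-bis(methoxymethoxy)-2-(3-methylbut-2-en-1-yl)benzene | CC(C)=CCc1c(OCOC)cc(OCC=C)cc1OCOC
A2 | alternative 1 | (3R)-3-{[4-(allyloxy)-2,6-bis(methoxymethoxy)phenyl]methyl}-2,2-dimethyloxirane | CC1(C)O[C@@H]1Cc1c(OCOC)cc(OCC=C)cc1OCOC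
A3 | alternative 2 | methyl 2-[2,4-bis(methoxymethoxy)phenyl]-6-[(3R)-3-(tert-butyldimethylsilyloxy)-2,10-dimethyl-6-oxoundeca-1,9-dien-5-yl]-3-(3-methylbut-2-en-1-yl)-4-oxo-4H-pyran-5-carboxylate (C5 of the side chain not defined) | C=C(C)[C@H](O[Si](C)(C)C(C)(C)C)CC(C(=O)CCC=C(C)C)c1oc(-c2ccc(OCOC)cc2OCOC)c(CC=C(C)C)c(=O)c1C(=O)OC
A4 | alternative 2 | 2-[2,4-bis(methoxymethoxy)phenyl]-8-[(2R)-2-(tert-butyldimethylsilyloxy)-3-methylbut-3-en-1-yl]-5,7-dihydroxy-3,6-bis(3-methylbut-2-en-1-yl)-4H-chromen-4-one | C=C(C)[C@H](O[Si](C)(C)C(C)(C)C)Cc1c(O)c(CC=C(C)C)c(O)c2c(=O)c(CC=C(C)C)c(-c3ccc(OCOC)cc3OCOC)oc12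
A5 | alternative 3 | 3-[(2R)-2-(tert-butyldimethylsilyloxy)-3-methylbut-3-en-1-yl]-2-hydroxy-4,6-bis(methoxymethoxy)-5-(3-methylbut-2-en-1-yl)benzaldehyde | C=C(C)[C@H](O[Si](C)(C)C(C)(C)C)Cc1c(O)c(C=O)c(OCOC)c(CC=C(C)C)c1OCOC
A6 | alternative 3 | 2,4-bis(methoxymethoxy)-1-(5-methylhex-4-en-1-yn-1-yl)benzene | CC(C)=CCC#Cc1ccc(OCOC)cc1OCOC
A7 | alternative 3 | 2-[2,4-bis(methoxymethoxy)phenyl]-8-[(2R)-2-(tert-butyldimethylsilyloxy)-3-methylbut-3-en-1-yl]-5,7-bis(methoxymethoxy)-3,6-bis(3-methylbut-2-en-1-yl)-4H-chromen-4-one | C=C(C)[C@H](O[Si](C)(C)C(C)(C)C)Cc1c(OCOC)c(CC=C(C)C)c(OCOC)c2c(=O)c(CC=C(C)C)c(-c3ccc(OCOC)cc3OCOC)oc12
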